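**Labels used throughout.** Ring A is the 4-hydroxy-3-methoxyphenyl ring on the stereocentre. Ring B is the 2,4-dihydroxyphenyl ring on the methylene. Ring C is the 2-hydroxy-3-methoxyphenyl ring that carries the stereocentre at C1 and the styryl group at C5. Ring D is the 3,5-dihydroxyphenyl ring. Cα is the stereogenic CH and Cβ the CH2. The target 16 is (S) at Cα (ring C > ring A > Cβ > H) and (E) at the stilbene.

## The problem

Target 16 is a 1,1,2-triarylethane: Cα carries rings A and C, Cβ joins it to ring B, and C5 of ring C carries an (E)-ethenyl link to ring D; six phenols are free and two are methyl ethers. The only stereocentre, Cα, has no neighbouring stereocentre to relay from and sits between two guaiacyl-type rings of almost the same size and donor strength, so a method that must tell ring A from ring C by shape has little to grip. The Cα–Cβ unit has to be bonded to three electron-rich arenes without 1,2-aryl shifts, without elimination to a stilbene and without loss of configuration through benzylic cations. The stilbene is para to the ring C oxygen and is therefore acid-sensitive, it does not survive catalytic hydrogenation, and the two methyl ethers rule out boron tribromide, so the final deprotection is narrowly constrained. The feature that the plan uses is the O–H on C2 of ring C, ortho to C1 which bears Cα: the atoms O–C2–C1–Cα are a latent ortho-quinone methide (O=C2–C1=Cα). In that form Cα is planar and electrophilic and the ring C oxygen is a hydrogen-bond acceptor two atoms from the prostereogenic carbon, while ring A, whose oxygen is para and can be capped, cannot do the same. The two near-identical rings thus become chemically distinct, and the triaryl skeleton can be assembled with no stereocontrol at all and Cα set afterwards by face-selective hydride delivery.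

## Retrosynthesis

**16 ⇒ 15.** Five O–CH2Ph bonds on rings A, B and D are cut. Benzyl ethers are chosen over silyl, acetal or ester groups because they survive Grignard reagents, the Brønsted acid of the key step and palladium catalysis, and because the benzylated blocks 2, 6 and 13 can be bought. The forward step must cleave five aryl benzyl ethers without reducing or protonating the stilbene and without touching the methyl ethers, which points to BCl3 with a cation scavenger at low temperature and excludes hydrogenolysis.

**15 ⇒ 12 + 14.** The C5(ring C)–vinyl bond is cut (Mizoroki–Heck). The stilbene is placed after the key step because, once present, it is para to the ring C oxygen and would offer the acid a second quinone methide pathway and the hydride donor a second acceptor. Bromide 12 needs no extra step for this handle, since the bromine is already in the commercial aldehyde 1. The forward step must give the (E)-alkene from an electron-rich bromophenol and leave Cα untouched.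

**12 ⇒ 10 (through 11).** The Cα–H bond is cut. Cutting any of the three Cα–C bonds in the stereodefining step would require a catalyst to distinguish ring A from ring C or a preformed stereocentre. The C–H cut leads back to quinone methide 11, in which ring C is part of the electrophile and ring A is a spectator. Carbinol 10 is not smaller than 12, but it is simpler where it matters: it is racemic, needs no alkene geometry and is reached by two carbonyl additions. The forward step must ionise 10 through ring C only and deliver hydride to one face of Cα in 11.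

**10 ⇒ 5 + 9 (9 ⇐ 8 ⇐ 7 ⇐ 6).** The Cα–Cβ bond is cut (benzylic Grignard addition to a diaryl ketone). The neighbouring cut, Cα–ring C, would need a metalated ring C, which is incompatible with its bromide, and an enolisable deoxybenzoin as acceptor. Ketone 5 has no α-hydrogen. Chloride 8 comes from the commercial aldehyde 6 through alcohol 7. Nothing stereochemical is asked of the forward step.

**5 ⇒ 4 ⇒ 1 + 3 (3 ⇐ 2).** The Cα–ring A bond is cut (aryl Grignard addition to a salicylaldehyde, then oxidation of carbinol 4). Aldehyde 1 already holds every ring C substituent in place: the C2 hydroxyl, the C3 methoxyl, the C5 bromide and Cα as the formyl carbon. The forward steps must tolerate the free phenol, which is never protected in the whole route.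

**14 ⇐ 13.** The vinyl C=C is cut (Wittig methylenation of the commercial aldehyde 13).

## Roads not taken

**Alternative 1:** the most obvious plan cuts the Cα–ring A bond by rhodium-catalysed asymmetric conjugate addition of boronic acid A2 to coumarin A1 (from 1 by olefination and lactonisation), giving dihydrocoumarin A3. Ring C is bound in the lactone, so the two aryl groups are differentiated and high selectivity can be expected. The weakness is constitutional: C3 of A3 is Cβ, and the lactone carbonyl carbon is one carbon too many. Ring B would have to replace it, which means opening and O-protection to acid A4 followed by a decarboxylative arylation. That coupling runs through a 2,2-diarylethyl radical, which is prone to 1,2-aryl (neophyl) migration and would scramble both connectivity and configuration, and its nickel catalyst would not tolerate the ring C bromide. The chosen plan builds Cβ–ring B by a plain carbonyl addition and needs no carbon excision.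

**Alternative 2:** a three-component cut of Cα–ring C and Cβ–B: copper/palladium-catalysed enantioselective arylboration of styrene A5 with bis(pinacolato)diboron and aryl bromide A6 to boronate A7, then an sp3–sp2 Suzuki–Miyaura coupling that brings in ring B as an aryl bromide. This is convergent and has precedent for 1,1,2-triarylethanes. Against it: ring C enters as an ortho-alkoxy, doubly flanked electrophile in the step that fixes the configuration; the C5 bromide cannot be present, so the stilbene handle must be a masked aldehyde (acetal on and off, then an olefination with a phosphonate that has to be made); and the coupling of the β-branched primary boronate A7 with an electron-rich ortho-substituted bromide invites β-hydride elimination. The ring C phenol would be protected and unused. The chosen plan has one uncertain catalytic step instead of two and keeps the bromide.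

**Alternative 3:** a stereospecific cut of Cα–ring C by 1,2-metalate rearrangement: carbamate A8 is lithiated, borylated with ring C boronate A9, rearranged to the tertiary boronate A10 and protodeboronated with retention. Each ring is introduced in its own step, so the similarity of rings A and C is irrelevant. Against it: A8 must first be made enantiopure (ketone synthesis, asymmetric reduction, carbamoylation); stoichiometric sec-butyllithium at low temperature excludes the aryl bromide; an ortho-alkoxy aryl group must migrate to a hindered centre from an ate complex that can dissociate when the benzylic carbanion is stabilised by an electron-rich ring; and four operations are spent on one stereocentre. The chosen plan sets Cα in one catalytic, enantioconvergent step from a racemate.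

Key step: step 6

**Assumptions.** Compounds 1, 2, 6 and 13 are taken as purchasable. The acid antipode in step 6 is the one that gives the configuration drawn; the sense of induction cannot be predicted with certainty for this substrate.

## Route

Step 1
Reactants: 1 5-bromo-2-hydroxy-3-methoxybenzaldehyde; 2 1-(benzyloxy)-4-bromo-2-methoxybenzene
Product: 4 2-{[4-(benzyloxy)-3-methoxyphenyl](hydroxy)methyl}-4-bromo-6-methoxyphenol (racemic diarylmethanol), via aryl Grignard reagent 3 (not isolated)
Conditions: 2 (2.3 equiv), Mg turnings, THF, 45 °C; then 1, 0 °C to rt; aq. NH4Cl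
Reagents that add atoms: none
Why: Grignard addition to a salicylaldehyde: the first equivalent of 3 is spent on the phenol O–H and the second adds to the formyl group; the ring C bromide does not exchange with an aryl Grignard reagent at these temperatures, and the new carbinol centre is racemic without consequence because step 2 removes it.

Step 2
Reactants: 4 2-{[4-(benzyloxy)-3-methoxyphenyl](hydroxy)methyl}-4-bromo-6-methoxyphenol
Product: 5 [4-(benzyloxy)-3-methoxyphenyl](5-bromo-2-hydroxy-3-methoxyphenyl)methanone
Conditions: activated MnO2 (10 equiv), CH2Cl2, rt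
Reagents that add atoms: none
Why: Oxidation of a doubly benzylic secondary alcohol with manganese dioxide, which is selective for benzylic carbinols and leaves the para-blocked phenol and the benzyl ether alone; the product is a hydrogen-bonded ortho-hydroxybenzophenone.

Step 3
Reactants: 6 2,4-bis(benzyloxy)benzaldehyde
Product: 7 [2,4-bis(benzyloxy)phenyl]methanol
Conditions: NaBH4, MeOH/THF, 0 °C
Reagents that add atoms: none
Why: Borohydride reduction of an aromatic aldehyde; no other reducible group is present.

Step 4
Reactants: 7 [2,4-bis(benzyloxy)phenyl]methanol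
Product: 8 2,4-bis(benzyloxy)-1-(chloromethyl)benzene
Conditions: MsCl, Et3N, CH2Cl2, 0 °C to rt; used at once
Reagents that add atoms: methanesulfonyl chloride, CS(=O)(=O)Cl
Why: Mesylation of an electron-rich benzylic alcohol, whose mesylate is displaced in the flask by the chloride released from the reagent; the conditions stay non-acidic, which avoids self-alkylation of the arene.

Step 5
Reactants: 5 [4-(benzyloxy)-3-methoxyphenyl](5-bromo-2-hydroxy-3-methoxyphenyl)methanone; 8 2,4-bis(benzyloxy)-1-(chloromethyl)benzene
Product: 10 2-{2-[2,4-bis(benzyloxy)phenyl]-1-[4-(benzyloxy)-3-methoxyphenyl]-1-hydroxyethyl}-4-bromo-6-methoxyphenol (racemic tertiary carbinol), via benzylic Grignard reagent 9 (not isolated)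
Conditions: 8 (2.6 equiv), Mg turnings, 2-methyltetrahydrofuran, 0 °C, slow addition; then 5, −20 °C to rt; aq. NH4Cl; neutral work-up, no acidic silica
Reagents that add atoms: none
Why: Grignard addition of a benzylic organomagnesium to a diaryl ketone that has no α-hydrogen, so enolisation cannot compete; one equivalent of 9 is spent on the phenol O–H, slow addition in 2-methyltetrahydrofuran holds back Wurtz coupling, and the racemic outcome is exactly what step 6 accepts.

Step 6
Reactants: 10 2-{2-[2,4-bis(benzyloxy)phenyl]-1-[4-(benzyloxy)-3-methoxyphenyl]-1-hydroxyethyl}-4-bromo-6-methoxyphenol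
Product: 12 2-{(1S)-2-[2,4-bis(benzyloxy)phenyl]-1-[4-(benzyloxy)-3-methoxyphenyl]ethyl}-4-bromo-6-methoxyphenol, via ortho-quinone methide 11 (not isolated)
Conditions: 3,3'-bis(2,4,6-triisopropylphenyl)-1,1'-binaphthalene-2,2'-diyl hydrogen phosphate (10 mol %, the enantiomer that delivers the (1S) product), diethyl 2,6-dimethyl-1,4-dihydropyridine-3,5-dicarboxylate (1.5 equiv), 5 Å molecular sieves, CH2Cl2, rt
Reagents that add atoms: none
Why: The phosphoric acid protonates the tertiary benzylic hydroxyl of 10 and water leaves to give the ortho-quinone methide 11 (O=C2–C1=Cα), the same planar species from either enantiomer of 10, so the step is enantioconvergent. The bifunctional acid holds 11 by a hydrogen bond from P–O–H to the quinone methide oxygen and the dihydropyridine by N–H···O=P, and hydride passes from C4 of the dihydropyridine to one face of Cα in this ternary assembly, the rearomatisation of ring C making the transfer irreversible. The closest known reaction type is the chiral-phosphoric-acid-catalysed transfer hydrogenation of ortho-quinone methides generated in the flask from ortho-hydroxy 1,1-diarylalkenes or ortho-hydroxybenzylic tertiary alcohols, which gives 1,1-diarylalkanes. No ring is closed. The new stereocentre at Cα is controlled by the catalyst alone, whose 2,4,6-triisopropylphenyl groups shield one face of the exocyclic C=C; the two geometric isomers of 11 interconvert by reversible addition of water, so the faster-reacting one is drained. The step needs ionisation through ring C and not ring A, which the benzyl ether on the ring A oxygen secures because only ring C can give a neutral hydrogen-bonded quinone methide, and it needs the 2-oxygen of ring B not to trap Cα as a dihydrobenzofuran, which its benzyl ether prevents. The aryl bromide and all ethers are inert to the weak acid and the hydride donor.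

Step 7
Reactants: 13 3,5-bis(benzyloxy)benzaldehyde
Product: 14 1,3-bis(benzyloxy)-5-ethenylbenzene
Conditions: Ph3PCH3Br, KOtBu, THF, 0 °C to rt
Reagents that add atoms: methyltriphenylphosphonium bromide, C[P+](c1ccccc1)(c1ccccc1)c1ccccc1.[Br-]
Why: Wittig methylenation of an aromatic aldehyde with the non-stabilised ylide; no stereochemistry is involved.

Step 8
Reactants: 12 2-{(1S)-2-[2,4-bis(benzyloxy)phenyl]-1-[4-(benzyloxy)-3-methoxyphenyl]ethyl}-4-bromo-6-methoxyphenol; 14 1,3-bis(benzyloxy)-5-ethenylbenzene
Product: 15 2-{(1S)-2-[2,4-bis(benzyloxy)phenyl]-1-[4-(benzyloxy)-3-methoxyphenyl]ethyl}-4-{(E)-2-[3,5-bis(benzyloxy)phenyl]ethenyl}-6-methoxyphenol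
Conditions: Pd(OAc)2 (5 mol %), P(o-tol)3 (12 mol %), Et3N, DMF, 100 °C, argon, dark
Reagents that add atoms: none
Why: Mizoroki–Heck reaction: zerovalent palladium inserts into the unhindered C5–Br bond, syn-insertion of the styrene and syn-β-hydride elimination give the (E)-stilbene; Cα–H is not acidic enough to be touched by triethylamine, so the configuration is kept.

Step 9
Reactants: 15 2-{(1S)-2-[2,4-bis(benzyloxy)phenyl]-1-[4-(benzyloxy)-3-methoxyphenyl]ethyl}-4-{(E)-2-[3,5-bis(benzyloxy)phenyl]ethenyl}-6-methoxyphenol
Product: 16 4-[(2S)-2-{5-[(E)-2-(3,5-dihydroxyphenyl)ethenyl]-2-hydroxy-3-methoxyphenyl}-2-(4-hydroxy-3-methoxyphenyl)ethyl]benzene-1,3-diol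
Conditions: BCl3 (1 M in CH2Cl2, excess), pentamethylbenzene (excess), CH2Cl2, −78 °C; then MeOH; work-up under argon
Reagents that add atoms: none
Why: Lewis-acid cleavage of aryl benzyl ethers with a non-basic cation scavenger: BCl3 activates each benzylic C–O bond and pentamethylbenzene traps the benzyl cation, which prevents C-benzylation of the phenolic rings; at −78 °C aryl methyl ethers are not cleaved and, unlike hydrogenolysis, nothing reduces the alkene.

## Compound list

1 | 5-bromo-2-hydroxy-3-methoxybenzaldehyde | O=Cc1cc(Br)cc(OC)c1O | starting material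
2 | 1-(benzyloxy)-4-bromo-2-methoxybenzene | COc1cc(Br)ccc1OCc1ccccc1 | starting material
3 | [4-(benzyloxy)-3-methoxyphenyl]magnesium bromide (not isolated) | COc1cc([Mg]Br)ccc1OCc1ccccc1 | intermediate
4 | 2-{[4-(benzyloxy)-3-methoxyphenyl](hydroxy)methyl}-4-bromo-6-methoxyphenol, racemic | COc1cc(C(O)c2cc(Br)cc(OC)c2O)ccc1OCc1ccccc1 | intermediate
5 | [4-(benzyloxy)-3-methoxyphenyl](5-bromo-2-hydroxy-3-methoxyphenyl)methanone | COc1cc(C(=O)c2cc(Br)cc(OC)c2O)ccc1OCc1ccccc1 | intermediate
6 | 2,4-bis(benzyloxy)benzaldehyde | O=Cc1ccc(OCc2ccccc2)cc1OCc1ccccc1 | starting material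
7 | [2,4-bis(benzyloxy)phenyl]methanol | OCc1ccc(OCc2ccccc2)cc1OCc1ccccc1 | intermediate
8 | 2,4-bis(benzyloxy)-1-(chloromethyl)benzene | ClCc1ccc(OCc2ccccc2)cc1OCc1ccccc1 | intermediate
9 | [2,4-bis(benzyloxy)benzyl]magnesium chloride (not isolated) | Cl[Mg]Cc1ccc(OCc2ccccc2)cc1OCc1ccccc1 | intermediate
10 | 2-{2-[2,4-bis(benzyloxy)phenyl]-1-[4-(benzyloxy)-3-methoxyphenyl]-1-hydroxyethyl}-4-bromo-6-methoxyphenol, racemic | COc1cc(C(O)(Cc2ccc(OCc3ccccc3)cc2OCc2ccccc2)c2cc(Br)cc(OC)c2O)ccc1OCc1ccccc1 | intermediate
11 | 6-{2-[2,4-bis(benzyloxy)phenyl]-1-[4-(benzyloxy)-3-methoxyphenyl]ethylidene}-4-bromo-2-methoxycyclohexa-2,4-dien-1-one, both geometries of the exocyclic C=C, interconverting (not isolated) | COC1=CC(Br)=CC(=C(Cc2ccc(OCc3ccccc3)cc2OCc2ccccc2)c2ccc(OCc3ccccc3)c(OC)c2)C1=O | intermediate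
12 | 2-{(1S)-2-[2,4-bis(benzyloxy)phenyl]-1-[4-(benzyloxy)-3-methoxyphenyl]ethyl}-4-bromo-6-methoxyphenol | COc1cc([C@H](Cc2ccc(OCc3ccccc3)cc2OCc2ccccc2)c2cc(Br)cc(OC)c2O)ccc1OCc1ccccc1 | intermediate
13 | 3,5-bis(benzyloxy)benzaldehyde | O=Cc1cc(OCc2ccccc2)cc(OCc2ccccc2)c1 | starting material
14 | 1,3-bis(benzyloxy)-5-ethenylbenzene | C=Cc1cc(OCc2ccccc2)cc(OCc2ccccc2)c1 | intermediate
15 | 2-{(1S)-2-[2,4-bis(benzyloxy)phenyl]-1-[4-(benzyloxy)-3-methoxyphenyl]ethyl}-4-{(E)-2-[3,5-bis(benzyloxy)phenyl]ethenyl}-6-methoxyphenol | COc1cc([C@H](Cc2ccc(OCc3ccccc3)cc2OCc2ccccc2)c2cc(/C=C/c3cc(OCc4ccccc4)cc(OCc4ccccc4)c3)cc(OC)c2O)ccc1OCc1ccccc1 | intermediate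
16 | 4-[(2S)-2-{5-[(E)-2-(3,5-dihydroxyphenyl)ethenyl]-2-hydroxy-3-methoxyphenyl}-2-(4-hydroxy-3-methoxyphenyl)ethyl]benzene-1,3-diol | COc1cc([C@H](Cc2ccc(O)cc2O)c2cc(/C=C/c3cc(O)cc(O)c3)cc(OC)c2O)ccc1O | target

## Step count and least certain steps

Total: 9 steps. Longest linear sequence: 6 steps (steps 1, 2, 5, 6, 8, 9 from 1 or 2; equally steps 3, 4, 5, 6, 8, 9 from 6).

**Step 6 (key step).** The most likely failure is insufficient facial discrimination in the hydride transfer. The two groups on Cα of 11 that the catalyst pocket must tell apart (ring A and the ring B methylene) are closer in size than the aryl/methyl pair of the known cases, and the two geometric isomers of 11 may be reduced with opposite sense. A second leak is proton loss from Cβ followed by reprotonation at Cα, which would give a ring-B-stabilised benzylic cation that is reduced without catalyst control. The fallback gives up asymmetric catalysis for resolution and sets out from 10. Ionic hydrogenation (Et3SiH, CF3CO2H, CH2Cl2, 0 °C) gives the racemic 2-{2-[2,4-bis(benzyloxy)phenyl]-1-[4-(benzyloxy)-3-methoxyphenyl]ethyl}-4-bromo-6-methoxyphenol F1. Preparative supercritical-fluid chromatography on an amylose tris(3,5-dimethylphenylcarbamate) phase then separates 12 from its (R)-enantiomer F2, and the route is rejoined at 12.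

**Step 5.** The likely failure is Wurtz-type homocoupling while magnesium inserts into the electron-rich benzylic chloride 8, together with slow addition to the poorly soluble, deactivated magnesium phenoxide of 5. The fallback avoids the benzylic organometallic altogether and sets out from 5 and 6. A crossed McMurry coupling (TiCl4, Zn dust, THF, reflux; 6 in excess) should give the (Z)-2-{2-[2,4-bis(benzyloxy)phenyl]-1-[4-(benzyloxy)-3-methoxyphenyl]ethenyl}-4-bromo-6-methoxyphenol F3 and its (E)-isomer F4 as a mixture. Under the conditions of step 6 both are protonated at Cβ, with the ring C phenol relaying the proton, so the mixture converges on 11 and the route is rejoined there and at 12; steps 3 and 4 are then not needed.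

**Step 8.** The likely failure is slow oxidative addition of zerovalent palladium into a C–Br bond para to a phenolate, so that catalyst decay and 1,1-arylation of 14 compete at the temperature required. The fallback replaces alkene insertion by cross-coupling of a preformed (E)-alkenylboron reagent and sets out from 13 and 12. A boron–Wittig reaction of 13 with 2,2'-methylenebis(4,4,5,5-tetramethyl-1,3,2-dioxaborolane) and lithium 2,2,6,6-tetramethylpiperidide (THF, −78 °C to rt) gives 2-{(E)-2-[3,5-bis(benzyloxy)phenyl]ethenyl}-4,4,5,5-tetramethyl-1,3,2-dioxaborolane F5. Suzuki–Miyaura coupling of F5 with 12 (Pd(OAc)2, 2-dicyclohexylphosphino-2',6'-dimethoxybiphenyl, K3PO4, dioxane/water, 60 °C) fixes regiochemistry and alkene geometry in the reagent and returns to the route at 15; step 7 is then not needed.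

**Step 9.** The likely failure is acid-induced loss of the stilbene during the fivefold ether cleavage: protonation at the alkene carbon next to ring D gives a cation stabilised by the ring C oxygen, which cyclises or oligomerises, and cleavage of five ethers may be incomplete. The fallback removes the benzyl groups before the alkene exists and sets out from 12:
- BCl3 and pentamethylbenzene (CH2Cl2, −78 °C) give 4-[(2S)-2-(5-bromo-2-hydroxy-3-methoxyphenyl)-2-(4-hydroxy-3-methoxyphenyl)ethyl]benzene-1,3-diol F6.
- Acetic anhydride and pyridine give its tetraacetate F7.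
- Mizoroki–Heck reaction of F7, now an electron-neutral bromide, with purchased 3,5-diacetoxystyrene (Pd(OAc)2, P(o-tol)3, Et3N, MeCN, 85 °C) gives the hexaacetate of the target F8.
- Methanolysis (K2CO3 cat., MeOH, 0 °C, argon) returns to the route at 16; steps 7 to 9 are then replaced.

## Further compounds

F1 | step 6 | 2-{2-[2,4-bis(benzyloxy)phenyl]-1-[4-(benzyloxy)-3-methoxyphenyl]ethyl}-4-bromo-6-methoxyphenol, racemic | COc1cc(C(Cc2ccc(OCc3ccccc3)cc2OCc2ccccc2)c2cc(Br)cc(OC)c2O)ccc1OCc1ccccc1
F2 | step 6 | 2-{(1R)-2-[2,4-bis(benzyloxy)phenyl]-1-[4-(benzyloxy)-3-methoxyphenyl]ethyl}-4-bromo-6-methoxyphenol | COc1cc([C@@H](Cc2ccc(OCc3ccccc3)cc2OCc2ccccc2)c2cc(Br)cc(OC)c2O)ccc1OCc1ccccc1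
F3 | step 5 | 2-{(Z)-2-[2,4-bis(benzyloxy)phenyl]-1-[4-(benzyloxy)-3-methoxyphenyl]ethenyl}-4-bromo-6-methoxyphenol | COc1cc(/C(=C/c2ccc(OCc3ccccc3)cc2OCc2ccccc2)c2cc(Br)cc(OC)c2O)ccc1OCc1ccccc1
F4 | step 5 | 2-{(E)-2-[2,4-bis(benzyloxy)phenyl]-1-[4-(benzyloxy)-3-methoxyphenyl]ethenyl}-4-bromo-6-methoxyphenol | COc1cc(/C(=C\c2ccc(OCc3ccccc3)cc2OCc2ccccc2)c2cc(Br)cc(OC)c2O)ccc1OCc1ccccc1
F5 | step 8 | 2-{(E)-2-[3,5-bis(benzyloxy)phenyl]ethenyl}-4,4,5,5-tetramethyl-1,3,2-dioxaborolane | CC1(C)OB(/C=C/c2cc(OCc3ccccc3)cc(OCc3ccccc3)c2)OC1(C)C
F6 | step 9 | 4-[(2S)-2-(5-bromo-2-hydroxy-3-methoxyphenyl)-2-(4-hydroxy-3-methoxyphenyl)ethyl]benzene-1,3-diol | COc1cc([C@H](Cc2ccc(O)cc2O)c2cc(Br)cc(OC)c2O)ccc1O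
F7 | step 9 | 4-[(2S)-2-[2-(acetyloxy)-5-bromo-3-methoxyphenyl]-2-[4-(acetyloxy)-3-methoxyphenyl]ethyl]-1,3-phenylene diacetate | COc1cc([C@H](Cc2ccc(OC(C)=O)cc2OC(C)=O)c2cc(Br)cc(OC)c2OC(C)=O)ccc1OC(C)=O
F8 | step 9 | hexaacetate of 16: 4-[(2S)-2-{2-(acetyloxy)-5-[(E)-2-(3,5-diacetoxyphenyl)ethenyl]-3-methoxyphenyl}-2-[4-(acetyloxy)-3-methoxyphenyl]ethyl]-1,3-phenylene diacetate | COc1cc([C@H](Cc2ccc(OC(C)=O)cc2OC(C)=O)c2cc(/C=C/c3cc(OC(C)=O)cc(OC(C)=O)c3)cc(OC)c2OC(C)=O)ccc1OC(C)=O
A1 | alternative 1 | 6-bromo-8-methoxy-2H-chromen-2-one | COc1cc(Br)cc2ccc(=O)oc12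
A2 | alternative 1 | [4-(benzyloxy)-3-methoxyphenyl]boronic acid | COc1cc(B(O)O)ccc1OCc1ccccc1
A3 | alternative 1 | (4S)-4-[4-(benzyloxy)-3-methoxyphenyl]-6-bromo-8-methoxy-3,4-dihydro-2H-chromen-2-one | COc1cc([C@@H]2CC(=O)Oc3c(OC)cc(Br)cc32)ccc1OCc1ccccc1
A4 | alternative 1 | (3S)-3-[4-(benzyloxy)-3-methoxyphenyl]-3-[2-(benzyloxy)-5-bromo-3-methoxyphenyl]propanoic acid | COc1cc([C@H](CC(=O)O)c2cc(Br)cc(OC)c2OCc2ccccc2)ccc1OCc1ccccc1
A5 | alternative 2 | 1-(benzyloxy)-4-ethenyl-2-methoxybenzene | C=Cc1ccc(OCc2ccccc2)c(OC)c1
A6 | alternative 2 | 2-[4-(benzyloxy)-3-bromo-5-methoxyphenyl]-1,3-dioxolane | COc1cc(C2OCCO2)cc(Br)c1OCc1ccccc1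
A7 | alternative 2 | 2-{(2S)-2-[4-(benzyloxy)-3-methoxyphenyl]-2-[2-(benzyloxy)-5-(1,3-dioxolan-2-yl)-3-methoxyphenyl]ethyl}-4,4,5,5-tetramethyl-1,3,2-dioxaborolane | COc1cc([C@H](CB2OC(C)(C)C(C)(C)O2)c2cc(C3OCCO3)cc(OC)c2OCc2ccccc2)ccc1OCc1ccccc1
A8 | alternative 3 | (1R)-2-[2,4-bis(benzyloxy)phenyl]-1-[4-(benzyloxy)-3-methoxyphenyl]ethyl N,N-di(propan-2-yl)carbamate | COc1cc([C@@H](Cc2ccc(OCc3ccccc3)cc2OCc2ccccc2)OC(=O)N(C(C)C)C(C)C)ccc1OCc1ccccc1
A9 | alternative 3 | 2-[2-(benzyloxy)-5-(1,3-dioxolan-2-yl)-3-methoxyphenyl]-4,4,5,5-tetramethyl-1,3,2-dioxaborolane | COc1cc(C2OCCO2)cc(B2OC(C)(C)C(C)(C)O2)c1OCc1ccccc1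
A10 | alternative 3 | 2-{(1S)-2-[2,4-bis(benzyloxy)phenyl]-1-[4-(benzyloxy)-3-methoxyphenyl]-1-[2-(benzyloxy)-5-(1,3-dioxolan-2-yl)-3-methoxyphenyl]ethyl}-4,4,5,5-tetramethyl-1,3,2-dioxaborolane | COc1cc([C@](B2OC(C)(C)C(C)(C)O2)(Cc2ccc(OCc3ccccc3)cc2OCc2ccccc2)c2cc(C3OCCO3)cc(OC)c2OCc2ccccc2)ccc1OCc1ccccc1
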